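**Strategy.** The cyclopentane ring of the hydrindane is opened at C1–C2 and C3–C3a (octahydroindene numbering). C1, the quaternary C7a and the ring-fusion carbon C3a then correspond to an ester α-carbon, a quaternary centre and a ketone carbon in 1,3-relationship, as in keto ester 6. In the key step the ester enolate adds to vinyltriphenylphosphonium bromide (C1–C2) and the resulting ylide closes onto the hindered C3a ketone by intramolecular Wittig reaction (C3=C3a). This Schweizer cyclopentene annulation inserts the two-carbon unit in one operation. Hydrogenation then sets the trans ring fusion, and a chiral-pool butenolide template delivers the side-chain stereocentres.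

Key step: step 4

Remark: locants C1–C7a refer to the octahydro-1H-indene core (C1 bears the side chain, C3a is the ring-fusion CH, C7a the methyl-bearing quaternary carbon). The (R)-ligand of step 2 is assumed to give the (R)-ketone, the mirror image of the sense of induction of the (S)-ligand.

**Route**

Step 1
Reactants: 1 2,2,6-trimethylcyclohexan-1-one (racemic); 2 allyl chloroformate
Product: 4 prop-2-en-1-yl 2,6,6-trimethylcyclohex-1-en-1-yl carbonate, via lithium enolate 3 (not isolated)
Conditions: LiHMDS, THF, 0 °C; then 2, −78 °C to rt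
Reagents that add atoms: allyl chloroformate (compound 2), C=CCOC(=O)Cl
Why: The ketone has a single enolisable position, so O-acylation of its enolate with the chloroformate (enol carbonate formation) should give one tetrasubstituted enol carbonate and erase the stereocentre of racemic 1.

Step 2
Reactants: 4 allyl enol carbonate
Product: 5 (2R)-2,6,6-trimethyl-2-(prop-2-en-1-yl)cyclohexan-1-one
Conditions: Pd2(dba)3 (2.5 mol%), (R)-t-Bu-PHOX (6.25 mol%), THF, 25 °C
Reagents that add atoms: none
Why: Decarboxylative Tsuji–Trost allylation (ionisation by zerovalent palladium, loss of CO2, allylation of the enolate within the chiral phosphinooxazoline complex) should set the quaternary C7a centre in high enantiomeric excess.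

Step 3
Reactants: 5 allyl ketone
Product: 6 methyl 2-[(1R)-1,3,3-trimethyl-2-oxocyclohexyl]acetate
Conditions: O3, NaOH (2.5 M in MeOH), CH2Cl2, −78 °C
Reagents that add atoms: ozone, O=[O+][O-]; methanol, CO
Why: Ozonolysis in basic methanol should convert the terminal alkene directly into the methyl ester (oxidative cleavage with methanol trapping), the ketone without α-hydrogens being inert.

Step 4
Reactants: 6 keto ester; 7 vinyltriphenylphosphonium bromide
Product: 10 methyl (7aR)-4,4,7a-trimethyl-2,4,5,6,7,7a-hexahydro-1H-indene-1-carboxylate (both C1 epimers), via lithium ester enolate 8 (not isolated), via phosphonium ylide 9 (not isolated)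
Conditions: LDA (1.05 equiv), THF, −78 °C; then 7, −78 °C to rt; then 65 °C
Reagents that add atoms: vinyltriphenylphosphonium bromide (compound 7), C=C[P+](c1ccccc1)(c1ccccc1)c1ccccc1.[Br-]
Why: The lithium ester enolate 8 adds in Michael fashion to the vinylphosphonium salt, forming C1–C2 and ylide 9, whose carbanion carbon C3 then attacks the C3a ketone and collapses through a spiro-oxaphosphetane to the C3=C3a alkene with loss of Ph3PO. The closest known reaction type is the Schweizer cyclopentene annulation of γ-oxo carbanions with vinylphosphonium salts. The five-membered ring closes by intramolecular Wittig olefination (5-exo-trig attack of the ylide on the carbonyl, then cycloreversion). No new stereocentre needs control here: C7a is carried from step 2, C1 forms as an epimer mixture that is corrected in step 6, and C3a stays sp2 until step 5. The step needs C-alkylation at the ester α-carbon and olefination of the ketone in preference to the ester; the substrate secures both because the ketone has no α-hydrogen and closure on the ester would need a four-membered ring. The ylide is less basic than an ester enolate, so it should not be quenched by the newly formed C1–H.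

Step 5
Reactants: 10 hydrindene ester
Product: 11 methyl (3aS,7aS)-4,4,7a-trimethyloctahydro-1H-indene-1-carboxylate (both C1 epimers)
Conditions: H2 (4 atm), 10% Pd/C, EtOAc, 25 °C
Reagents that add atoms: none
Why: Heterogeneous syn-hydrogenation should deliver hydrogen to the face of the C3=C3a alkene opposite the angular C7a methyl group (as in the hydrogenation of steroidal Δ14-alkenes to 14α-products), setting C3a and the trans ring fusion.

Step 6
Reactants: 11 trans-hydrindane ester (C1 epimers)
Product: 12 methyl (1S,3aS,7aS)-4,4,7a-trimethyloctahydro-1H-indene-1-carboxylate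
Conditions: NaOMe (0.5 equiv), MeOH, 65 °C; chromatography, minor C1 epimer re-subjected
Reagents that add atoms: none
Why: Base-mediated epimerisation α to the ester (thermodynamic control) should favour the ester cis to the angular methyl group, as for 17β-carboxylates of trans-fused steroid C/D rings, which sets C1.

Step 7
Reactants: 12 ester
Product: 14 1-[(1S,3aS,7aS)-4,4,7a-trimethyloctahydro-1H-inden-1-yl]ethan-1-one, via α-silyl ketone 13 (not isolated)
Conditions: Me3SiCH2Li (2.5 equiv), THF/pentane, 0 °C to rt; then MeOH, rt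
Reagents that add atoms: (trimethylsilyl)methyllithium, [Li]C[Si](C)(C)C
Why: Acyl substitution by the α-silyl carbanion gives an α-silyl ketone that is protected from over-addition as its enolate (formed on the silylmethyl side, so C1 is not touched), and methanolysis of the C–Si bond should then release the methyl ketone.

Step 8
Reactants: 14 methyl ketone
Product: 16 1-[(1S,3aS,7aS)-4,4,7a-trimethyloctahydro-1H-inden-1-yl]ethenyl trifluoromethanesulfonate, via potassium enolate 15 (not isolated)
Conditions: KHMDS, THF, −78 °C; then PhNTf2, −78 to 0 °C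
Reagents that add atoms: N-phenylbis(trifluoromethanesulfonimide), O=S(=O)(N(c1ccccc1)S(=O)(=O)C(F)(F)F)C(F)(F)F
Why: Kinetic deprotonation at the methyl group rather than at the hindered C1–H, followed by O-sulfonylation (enol triflate formation), should give the 1,1-disubstituted alkenyl triflate without loss of the C1 configuration.

Step 9
Reactants: 17 (5S)-5-(hydroxymethyl)furan-2(5H)-one
Product: 18 (5S)-5-{[(triethylsilyl)oxy]methyl}furan-2(5H)-one
Conditions: Et3SiCl, imidazole, CH2Cl2, 0 °C
Reagents that add atoms: chlorotriethylsilane, CC[Si](Cl)(CC)CC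
Why: Silylation of the primary alcohol installs the more labile of two silyl ethers, to be removed first in step 13.

Step 10
Reactants: 18 butenolide
Product: 19 (4R,5S)-4-(hydroxymethyl)-5-{[(triethylsilyl)oxy]methyl}oxolan-2-one
Conditions: benzophenone (0.1 equiv), MeOH (solvent), hν (350 nm), degassed, rt
Reagents that add atoms: methanol, CO
Why: Photosensitised radical conjugate addition (Giese-type addition of the hydroxymethyl radical) should occur at the β-carbon anti to the C5 substituent, setting C4 trans to C5.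

Step 11
Reactants: 19 hydroxymethyl lactone
Product: 20 (4R,5S)-4-{[(tert-butyldimethylsilyl)oxy]methyl}-5-{[(triethylsilyl)oxy]methyl}oxolan-2-one
Conditions: t-BuMe2SiCl, imidazole, DMF, rt
Reagents that add atoms: tert-butyl(chloro)dimethylsilane, CC(C)(C)[Si](C)(C)Cl
Why: Silylation of the new primary alcohol gives the more robust silyl ether, which must survive until step 15.

Step 12
Reactants: 20 lactone; 16 alkenyl triflate
Product: 22 (3R,4R,5S)-4-{[(tert-butyldimethylsilyl)oxy]methyl}-5-{[(triethylsilyl)oxy]methyl}-3-{1-[(1R,3aS,7aS)-4,4,7a-trimethyloctahydro-1H-inden-1-yl]ethenyl}oxolan-2-one, via zinc enolate 21 (not isolated)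
Conditions: LiHMDS, THF, −78 °C; ZnCl2, −78 to 0 °C; then 16, Pd2(dba)3 (2.5 mol%), XPhos (10 mol%), THF, 50 °C
Reagents that add atoms: none
Why: Negishi-type palladium-catalysed α-alkenylation of the weakly basic zinc enolate should place the alkenyl group anti to the C4 substituent (C3 trans to C4), and the minor enantiomeric series of 16 becomes a separable diastereomer.

Step 13
Reactants: 22 coupled lactone
Product: 23 (3R,4R,5S)-4-{[(tert-butyldimethylsilyl)oxy]methyl}-5-(hydroxymethyl)-3-{1-[(1R,3aS,7aS)-4,4,7a-trimethyloctahydro-1H-inden-1-yl]ethenyl}oxolan-2-one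
Conditions: PPTS (0.2 equiv), MeOH/CH2Cl2, 0 °C
Reagents that add atoms: none
Why: Acid-catalysed methanolysis should cleave the primary triethylsilyl ether much faster than the primary tert-butyldimethylsilyl ether (selective desilylation).

Step 14
Reactants: 23 primary alcohol
Product: 24 (2S,3R,4R)-3-{[(tert-butyldimethylsilyl)oxy]methyl}-5-oxo-4-{1-[(1R,3aS,7aS)-4,4,7a-trimethyloctahydro-1H-inden-1-yl]ethenyl}oxolane-2-carboxylic acid
Conditions: TEMPO (0.2 equiv), PhI(OAc)2 (2.5 equiv), NaHCO3, MeCN/H2O (1:1), 0 °C to rt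
Reagents that add atoms: water, O
Why: Oxoammonium-catalysed oxidation takes the primary alcohol through the aldehyde hydrate to the acid; the ring oxygen on the neighbouring carbon is still acylated, so no free 1,2-diol is exposed to cleavage, and the alkene and silyl ether should be inert.

Step 15
Reactants: 24 lactone acid
Product: 26 (3S,4R)-3-hydroxy-4-{(2R)-1-hydroxy-3-[(1R,3aS,7aS)-4,4,7a-trimethyloctahydro-1H-inden-1-yl]but-3-en-2-yl}oxolan-2-one, via dihydroxy acid 25 (not isolated)
Conditions: LiHMDS (1.0 equiv), THF, −78 °C; LiBH4 (2 equiv), 0 °C to rt; then 1 M HCl, MeOH/THF, rt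
Reagents that add atoms: none
Why: Hydride reduction should open the lactone to the primary alcohol and the free secondary hydroxyl while the pre-formed lithium carboxylate is inert, and the acidic phase then removes the silyl ether and closes the thermodynamically preferred γ-lactone onto the liberated hydroxymethyl group (chemoselective reduction, then translactonisation).

Step 16
Reactants: 26 diol lactone
Product: 27 (2R)-2-[(3R,4S)-4-hydroxy-5-oxooxolan-3-yl]-3-[(1R,3aS,7aS)-4,4,7a-trimethyloctahydro-1H-inden-1-yl]but-3-en-1-yl acetate (target)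
Conditions: AcCl (1.05 equiv), 2,4,6-collidine, CH2Cl2, −78 °C
Reagents that add atoms: acetyl chloride, CC(Cl)=O
Why: Selective O-acylation should take place at the primary alcohol, the secondary α-hydroxyl of the lactone being hindered and poorly nucleophilic.

**Compound list**

1 | 2,2,6-trimethylcyclohexan-1-one (racemic) | CC1CCCC(C)(C)C1=O | starting material
2 | allyl chloroformate | C=CCOC(=O)Cl | starting material
3 | lithium 2,6,6-trimethylcyclohex-1-en-1-olate | [Li+].[O-]C1=C(C)CCCC1(C)C | intermediate
4 | prop-2-en-1-yl 2,6,6-trimethylcyclohex-1-en-1-yl carbonate | C=CCOC(=O)OC1=C(C)CCCC1(C)C | intermediate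
5 | (2R)-2,6,6-trimethyl-2-(prop-2-en-1-yl)cyclohexan-1-one | C=CC[C@@]1(C)CCCC(C)(C)C1=O | intermediate
6 | methyl 2-[(1R)-1,3,3-trimethyl-2-oxocyclohexyl]acetate | COC(=O)C[C@@]1(C)CCCC(C)(C)C1=O | intermediate
7 | vinyltriphenylphosphonium bromide | C=C[P+](c1ccccc1)(c1ccccc1)c1ccccc1.[Br-] | starting material
8 | lithium ester enolate of 6 | [Li+].[O-]C(OC)=C[C@@]1(C)CCCC(C)(C)C1=O | intermediate
9 | methyl 2-[(1R)-1,3,3-trimethyl-2-oxocyclohexyl]-4-(triphenyl-λ5-phosphanylidene)butanoate (ylide, both C2 epimers) | COC(=O)C(CC=P(c1ccccc1)(c1ccccc1)c1ccccc1)[C@@]1(C)CCCC(C)(C)C1=O | intermediate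
10 | methyl (7aR)-4,4,7a-trimethyl-2,4,5,6,7,7a-hexahydro-1H-indene-1-carboxylate (both C1 epimers) | COC(=O)C1CC=C2C(C)(C)CCC[C@]12C | intermediate
11 | methyl (3aS,7aS)-4,4,7a-trimethyloctahydro-1H-indene-1-carboxylate (both C1 epimers) | COC(=O)C1CC[C@H]2C(C)(C)CCC[C@]12C | intermediate
12 | methyl (1S,3aS,7aS)-4,4,7a-trimethyloctahydro-1H-indene-1-carboxylate | COC(=O)[C@H]1CC[C@H]2C(C)(C)CCC[C@]12C | intermediate
13 | 1-[(1S,3aS,7aS)-4,4,7a-trimethyloctahydro-1H-inden-1-yl]-2-(trimethylsilyl)ethan-1-one | C[Si](C)(C)CC(=O)[C@H]1CC[C@H]2C(C)(C)CCC[C@]12C | intermediate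
14 | 1-[(1S,3aS,7aS)-4,4,7a-trimethyloctahydro-1H-inden-1-yl]ethan-1-one | CC(=O)[C@H]1CC[C@H]2C(C)(C)CCC[C@]12C | intermediate
15 | potassium enolate of 14 (methyl side) | [K+].[O-]C(=C)[C@H]1CC[C@H]2C(C)(C)CCC[C@]12C | intermediate
16 | 1-[(1S,3aS,7aS)-4,4,7a-trimethyloctahydro-1H-inden-1-yl]ethenyl trifluoromethanesulfonate | C=C(OS(=O)(=O)C(F)(F)F)[C@H]1CC[C@H]2C(C)(C)CCC[C@]12C | intermediate
17 | (5S)-5-(hydroxymethyl)furan-2(5H)-one | O=C1C=C[C@@H](CO)O1 | starting material
18 | (5S)-5-{[(triethylsilyl)oxy]methyl}furan-2(5H)-one | O=C1C=C[C@@H](CO[Si](CC)(CC)CC)O1 | intermediate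
19 | (4R,5S)-4-(hydroxymethyl)-5-{[(triethylsilyl)oxy]methyl}oxolan-2-one | O=C1C[C@H](CO)[C@@H](CO[Si](CC)(CC)CC)O1 | intermediate
20 | (4R,5S)-4-{[(tert-butyldimethylsilyl)oxy]methyl}-5-{[(triethylsilyl)oxy]methyl}oxolan-2-one | O=C1C[C@H](CO[Si](C)(C)C(C)(C)C)[C@@H](CO[Si](CC)(CC)CC)O1 | intermediate
21 | chlorozinc enolate of 20 | Cl[Zn]OC1=C[C@H](CO[Si](C)(C)C(C)(C)C)[C@@H](CO[Si](CC)(CC)CC)O1 | intermediate
22 | (3R,4R,5S)-4-{[(tert-butyldimethylsilyl)oxy]methyl}-5-{[(triethylsilyl)oxy]methyl}-3-{1-[(1R,3aS,7aS)-4,4,7a-trimethyloctahydro-1H-inden-1-yl]ethenyl}oxolan-2-one | C=C([C@H]1CC[C@H]2C(C)(C)CCC[C@]12C)[C@@H]1C(=O)O[C@H](CO[Si](CC)(CC)CC)[C@H]1CO[Si](C)(C)C(C)(C)C | intermediate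
23 | (3R,4R,5S)-4-{[(tert-butyldimethylsilyl)oxy]methyl}-5-(hydroxymethyl)-3-{1-[(1R,3aS,7aS)-4,4,7a-trimethyloctahydro-1H-inden-1-yl]ethenyl}oxolan-2-one | C=C([C@H]1CC[C@H]2C(C)(C)CCC[C@]12C)[C@@H]1C(=O)O[C@H](CO)[C@H]1CO[Si](C)(C)C(C)(C)C | intermediate
24 | (2S,3R,4R)-3-{[(tert-butyldimethylsilyl)oxy]methyl}-5-oxo-4-{1-[(1R,3aS,7aS)-4,4,7a-trimethyloctahydro-1H-inden-1-yl]ethenyl}oxolane-2-carboxylic acid | C=C([C@H]1CC[C@H]2C(C)(C)CCC[C@]12C)[C@@H]1C(=O)O[C@H](C(=O)O)[C@H]1CO[Si](C)(C)C(C)(C)C | intermediate
25 | (2S,3R,4R)-3-{[(tert-butyldimethylsilyl)oxy]methyl}-2-hydroxy-4-(hydroxymethyl)-5-[(1R,3aS,7aS)-4,4,7a-trimethyloctahydro-1H-inden-1-yl]hex-5-enoic acid | C=C([C@H]1CC[C@H]2C(C)(C)CCC[C@]12C)[C@H](CO)[C@H](CO[Si](C)(C)C(C)(C)C)[C@H](O)C(=O)O | intermediate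
26 | (3S,4R)-3-hydroxy-4-{(2R)-1-hydroxy-3-[(1R,3aS,7aS)-4,4,7a-trimethyloctahydro-1H-inden-1-yl]but-3-en-2-yl}oxolan-2-one | C=C([C@H]1CC[C@H]2C(C)(C)CCC[C@]12C)[C@H](CO)[C@@H]1COC(=O)[C@H]1O | intermediate
27 | (2R)-2-[(3R,4S)-4-hydroxy-5-oxooxolan-3-yl]-3-[(1R,3aS,7aS)-4,4,7a-trimethyloctahydro-1H-inden-1-yl]but-3-en-1-yl acetate | C=C([C@H]1CC[C@H]2C(C)(C)CCC[C@]12C)[C@H](COC(C)=O)[C@@H]1COC(=O)[C@H]1O | target

**Step count and risks**

Total step count: 16. Longest linear sequence: 13 steps (steps 1–8 and 12–16); steps 9–11 prepare the lactone fragment.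

Steps most likely to fail:

1. Step 4. The intramolecular Wittig closure may stall at the ketone flanked by two quaternary carbons, so that ylide 9 is lost to protonation or slow decomposition instead of closing. The fallback sets out from 6 and makes the two bonds in separate operations. The lithium enolate of 6 is C-allylated (LDA, THF, −78 °C; allyl bromide) to give methyl 2-[(1R)-1,3,3-trimethyl-2-oxocyclohexyl]pent-4-enoate F1. Ozonolysis (O3, CH2Cl2, −78 °C; Me2S) gives methyl 4-oxo-2-[(1R)-1,3,3-trimethyl-2-oxocyclohexyl]butanoate F2. Intramolecular McMurry coupling of the aldehyde with the hindered ketone (TiCl3(DME)1.5, Zn–Cu couple, DME, reflux; low-valent titanium) closes C3=C3a and comes back to the route at 10.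

2. Step 12. Reductive elimination at the congested α-carbon may be slow, and the new double bond may migrate into conjugation with the lactone through re-enolisation of the product. The fallback reverses the polarity of the lactone and sets out from 20 and 16. The silyl ketene acetal of 20 (LiHMDS, Me3SiCl, THF, −78 °C) is brominated with N-bromosuccinimide to give (3S,4R,5S)-3-bromo-4-{[(tert-butyldimethylsilyl)oxy]methyl}-5-{[(triethylsilyl)oxy]methyl}oxolan-2-one F5, with bromine trans to the C4 substituent. Triflate 16 is converted (Me3SnSnMe3, Pd(PPh3)4, LiCl, THF, 60 °C) into trimethyl{1-[(1S,3aS,7aS)-4,4,7a-trimethyloctahydro-1H-inden-1-yl]ethenyl}stannane F6. Stille coupling of F5 with F6 under neutral conditions (Pd2(dba)3, tri(2-furyl)phosphine, THF, 60 °C) should give the trans product and comes back to the route at 22.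

3. Step 5. Facial selectivity of hydrogen delivery may be poor, in particular for the C1 epimer whose ester lies anti to the angular methyl group, which would give cis-fused material. The fallback sets out from 10. Hydroboration–oxidation (BH3·SMe2, THF, 0 °C; NaOH, H2O2) adds boron and hydrogen cis from the face opposite the angular methyl and gives methyl (3S,3aS,7aS)-3-hydroxy-4,4,7a-trimethyloctahydro-1H-indene-1-carboxylate F3. Xanthate formation (NaH, CS2, MeI, THF) gives methyl (3S,3aS,7aS)-4,4,7a-trimethyl-3-{[(methylsulfanyl)carbonothioyl]oxy}octahydro-1H-indene-1-carboxylate F4. Barton–McCombie deoxygenation (Bu3SnH, AIBN, toluene, 80 °C) comes back to the route at 11.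

Further compounds

F1 | step 4 | methyl 2-[(1R)-1,3,3-trimethyl-2-oxocyclohexyl]pent-4-enoate (both C2 epimers) | C=CCC(C(=O)OC)[C@@]1(C)CCCC(C)(C)C1=O
F2 | step 4 | methyl 4-oxo-2-[(1R)-1,3,3-trimethyl-2-oxocyclohexyl]butanoate (both C2 epimers) | O=CCC(C(=O)OC)[C@@]1(C)CCCC(C)(C)C1=O
F5 | step 12 | (3S,4R,5S)-3-bromo-4-{[(tert-butyldimethylsilyl)oxy]methyl}-5-{[(triethylsilyl)oxy]methyl}oxolan-2-one | O=C1[C@@H](Br)[C@H](CO[Si](C)(C)C(C)(C)C)[C@@H](CO[Si](CC)(CC)CC)O1
F6 | step 12 | trimethyl{1-[(1S,3aS,7aS)-4,4,7a-trimethyloctahydro-1H-inden-1-yl]ethenyl}stannane | C=C([Sn](C)(C)C)[C@H]1CC[C@H]2C(C)(C)CCC[C@]12C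
F3 | step 5 | methyl (3S,3aS,7aS)-3-hydroxy-4,4,7a-trimethyloctahydro-1H-indene-1-carboxylate (both C1 epimers) | COC(=O)C1C[C@H](O)[C@H]2C(C)(C)CCC[C@]12C
F4 | step 5 | methyl (3S,3aS,7aS)-4,4,7a-trimethyl-3-{[(methylsulfanyl)carbonothioyl]oxy}octahydro-1H-indene-1-carboxylate (both C1 epimers) | COC(=O)C1C[C@H](OC(=S)SC)[C@H]2C(C)(C)CCC[C@]12C
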